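**Retrosynthetic overview**

1. Target 36 ⇒ (desilylation) 35 ⇒ Mitsunobu ester bond, with inversion at C6 of the alkaloid, between 6-epi-incarvilline 33 and dienoic acid 21; 21 ⇒ ester bond between the protected cyclohexanediol 14 and acid 17, which comes from geranyl acetate.
2. Cyclohexane ring: the CH2–CH2 bond between C2 (next to the tertiary carbinol C1) and C3 (next to the secondary carbinol C4) is formed in step 5. Anodic oxidation of the open-chain silyl enol ether 8 closes the cyclohexanone and, by Boc-carbonate capture of the resulting tertiary cation, a temporary spiro 1,3-dioxan-2-one in the same operation; 8 comes from isoprenol and allyl bromide.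
3. Enabling feature: the cyclohexane ring carries oxygen at C1 and C4, and C1 also carries the 2-oxyethyl arm. C4 can therefore be a ketone whose enol carbon C3 is the oxidisable terminus, C1 can be the cationic end of a 1,1-disubstituted alkene, and the arm oxygen lies 1,3 to the C1 oxygen, which fits a six-membered cyclic carbonate. The ring is symmetric about C1···C4, so no stereocentre arises until the ketone is reduced (step 6, trans).
4. Alkaloid: the cyclopentane is bought as (R)-4-silyloxycyclopentenone. C7a is set by anti radical conjugate addition, C7 by trans enolate methylation, the piperidine ring is closed by reductive Heck cyclisation onto the enone (cis fusion, C4a), then C4 by hydrogenation and C6 by hydride reduction followed by Mitsunobu inversion.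
5. Ring order: cyclohexanone and spiro-carbonate rings together (step 5), piperidine ring (step 19); the carbonate ring is opened again in step 8.

Key step: step 5

Remark: the two descriptors on the cyclohexane ring are read as a trans relation between the tertiary and the secondary hydroxyl (arm and secondary hydroxyl cis); this ring is achiral, so only the relative configuration has to be made.

**Route**

Step 1
Reactants: 1 3-methylbut-3-en-1-ol (isoprenol); 2 allyl bromide
Product: 4 3-methylidenehept-6-en-1-ol, via isoprenol C,O-dilithio dianion 3 (not isolated)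
Conditions: n-BuLi (2.2 equiv), TMEDA, Et2O, 0 °C to rt; then 2, −78 °C to rt
Reagents that add atoms: none
Why: Double deprotonation gives a 2-substituted allyl anion whose two termini are equivalent, so C-allylation (SN2 alkylation of an allyllithium) can only give the 1,1-disubstituted alkene; no stereocentre is formed.

Step 2
Reactants: 4 3-methylidenehept-6-en-1-ol
Product: 5 tert-butyl (3-methylidenehept-6-en-1-yl) carbonate
Conditions: Boc2O, DMAP (10 mol %), CH2Cl2, 0 °C to rt
Reagents that add atoms: di-tert-butyl dicarbonate, CC(C)(C)OC(=O)OC(=O)OC(C)(C)C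
Why: DMAP-catalysed acylation of the primary alcohol (carbonate formation) installs the group that later captures the cation; no stereocentre.

Step 3
Reactants: 5 tert-butyl (3-methylidenehept-6-en-1-yl) carbonate
Product: 6 tert-butyl (3-methylidene-6-oxoheptyl) carbonate
Conditions: PdCl2 (10 mol %), CuCl (1 equiv), O2 (1 atm), DMF/H2O 7:1, rt
Reagents that add atoms: water (source of the ketone oxygen; O2 is the terminal oxidant), O
Why: Wacker–Tsuji oxidation converts only the monosubstituted alkene into the methyl ketone, since 1,1-disubstituted alkenes are inert to this catalyst system; no stereocentre.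

Step 4
Reactants: 6 tert-butyl (3-methylidene-6-oxoheptyl) carbonate
Product: 8 tert-butyl {6-[(tert-butyldimethylsilyl)oxy]-3-methylidenehept-6-en-1-yl} carbonate, via kinetic lithium enolate 7 (not isolated)
Conditions: LiN(i-Pr)2 (1.15 equiv), THF, −78 °C, slow addition of 6; then TBSCl, DMPU, −78 to 0 °C
Reagents that add atoms: tert-butyldimethylsilyl chloride, CC(C)(C)[Si](C)(C)Cl
Why: Kinetic deprotonation at the methyl group by the hindered amide at −78 °C (faster than attack on the tert-butyl carbonate) and O-silylation should give the terminal silyl enol ether (kinetic enolate trapping); no stereocentre.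

Step 5
Reactants: 8 tert-butyl {6-[(tert-butyldimethylsilyl)oxy]-3-methylidenehept-6-en-1-yl} carbonate
Product: 11 1,3-dioxaspiro[5.5]undecane-2,9-dione, via tertiary 4-oxocyclohexyl cation 9 (not isolated), via 2-tert-butoxy-1,3-dioxan-2-ylium ion 10 (not isolated)
Conditions: constant-current electrolysis, undivided cell, reticulated vitreous carbon anode, platinum cathode, 2.2 F/mol, n-Bu4NPF6 (0.1 M), 2,6-lutidine (3 equiv), CH2Cl2/(CF3)2CHOH 9:1, rt
Reagents that add atoms: none
Why: Proposed new method: anodic one-electron oxidation of the silyl enol ether (the only group expected to be oxidised well below the isolated alkene and the carbonate) gives a radical cation whose terminal enol carbon bonds to the CH2 terminus of the 1,1-disubstituted alkene; the resulting tertiary radical is oxidised at the anode to cation 9, the Boc carbonyl oxygen adds to give 10, and loss of the tert-butyl group as isobutene and of the silyl group to hexafluoroisopropanol (protons are reduced to H2 at the cathode) should leave 11. The closest known reaction types are anodic enol ether–olefin couplings and the oxidative cyclisations of unsaturated silyl enol ethers with (NH4)2Ce(NO3)6 or Cu(OTf)2, together with the tert-butyl carbonate capture of cationic centres known from iodocarbonate cyclisations; their union in one electrolysis is what is new. The cyclohexanone ring closes 6-endo-trig with respect to the alkene (the enol C–O carbon ends up inside the ring), and the 1,3-dioxan-2-one closes by 6-exo attack of the carbonate oxygen on the tertiary cation. No stereocentre is created, because the spiro carbon lies on the mirror plane of the 4-oxocyclohexane ring, so stereocontrol is deferred to step 6. The step needs 6-endo over 5-exo regioselectivity, which the 1,1-disubstitution of the alkene (attack at CH2 gives a tertiary radical or cation) and the position of the carbonyl carbon inside the forming ring should secure, and it needs cation capture to beat proton loss, which the six-membered neighbouring-group geometry of the carbonate and the non-nucleophilic medium should secure.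

Step 6
Reactants: 11 1,3-dioxaspiro[5.5]undecane-2,9-dione
Product: 12 trans-9-hydroxy-1,3-dioxaspiro[5.5]undecan-2-one (9-OH trans to O1)
Conditions: Li[HB(s-Bu)3] (1.1 equiv), THF, −78 °C; then H2O
Reagents that add atoms: none
Why: Equatorial hydride delivery by the bulky borohydride to the chair with the carbonate oxygen axial (smaller than CH2 and electrostatically favoured in 4-oxy-cyclohexanones) should give the axial alcohol, i.e. the 1,4-trans relation of the two ring oxygens (diastereoselective ketone reduction).

Step 7
Reactants: 12 trans-9-hydroxy-1,3-dioxaspiro[5.5]undecan-2-one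
Product: 13 trans-9-[(tert-butyldimethylsilyl)oxy]-1,3-dioxaspiro[5.5]undecan-2-one
Conditions: TBSCl, imidazole, DMF, rt
Reagents that add atoms: tert-butyldimethylsilyl chloride, CC(C)(C)[Si](C)(C)Cl
Why: Silyl ether formation masks the secondary alcohol so that only the primary hydroxyl is acylated later; configuration untouched.

Step 8
Reactants: 13 trans-9-[(tert-butyldimethylsilyl)oxy]-1,3-dioxaspiro[5.5]undecan-2-one
Product: 14 trans-4-[(tert-butyldimethylsilyl)oxy]-1-(2-hydroxyethyl)cyclohexan-1-ol (silyloxy group trans to the tertiary hydroxyl)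
Conditions: K2CO3 (0.3 equiv), MeOH, rt
Reagents that add atoms: none
Why: Base-catalysed methanolysis (transesterification) of the six-membered cyclic carbonate releases the primary and tertiary hydroxyls while the silyl ether survives; no stereocentre changes.

Step 9
Reactants: 15 geranyl acetate
Product: 16 (2E,6E)-3,7-dimethyl-8-oxoocta-2,6-dien-1-yl acetate
Conditions: SeO2 (1.2 equiv), 1,4-dioxane, 80 °C
Reagents that add atoms: selenium dioxide, O=[Se]=O
Why: Riley allylic oxidation (ene reaction, then [2,3]-sigmatropic shift) attacks the E-methyl group of the terminal trisubstituted alkene and should give the (E)-enal, the acetate blocking the other allylic terminus.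

Step 10
Reactants: 16 (2E,6E)-3,7-dimethyl-8-oxoocta-2,6-dien-1-yl acetate
Product: 17 (2E,6E)-8-acetoxy-2,6-dimethylocta-2,6-dienoic acid
Conditions: NaClO2, NaH2PO4, 2-methylbut-2-ene, t-BuOH/H2O, 0 °C to rt
Reagents that add atoms: sodium chlorite, [Na+].[O-]Cl=O
Why: Pinnick oxidation converts the enal into the acid without touching the alkenes (hypochlorous acid is scavenged) or their geometry.

Step 11
Reactants: 14 trans-4-[(tert-butyldimethylsilyl)oxy]-1-(2-hydroxyethyl)cyclohexan-1-ol; 17 (2E,6E)-8-acetoxy-2,6-dimethylocta-2,6-dienoic acid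
Product: 18 2-{trans-4-[(tert-butyldimethylsilyl)oxy]-1-hydroxycyclohexyl}ethyl (2E,6E)-8-acetoxy-2,6-dimethylocta-2,6-dienoate
Conditions: EDC·HCl (1.3 equiv), DMAP (0.2 equiv), CH2Cl2, 0 °C to rt
Reagents that add atoms: none
Why: Steglich esterification acylates the primary alcohol only, the tertiary alcohol being too hindered, and the α-methyl enoic acid does not isomerise on activation.

Step 12
Reactants: 18 the acetate ester above
Product: 19 2-{trans-4-[(tert-butyldimethylsilyl)oxy]-1-hydroxycyclohexyl}ethyl (2E,6E)-8-hydroxy-2,6-dimethylocta-2,6-dienoate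
Conditions: K2CO3 (0.2 equiv), MeOH, 0 °C
Reagents that add atoms: none
Why: Mild methanolysis (transesterification) should remove the unhindered acetate much faster than the α-branched conjugated ester.

Step 13
Reactants: 19 the allylic alcohol above
Product: 20 2-{trans-4-[(tert-butyldimethylsilyl)oxy]-1-hydroxycyclohexyl}ethyl (2E,6E)-2,6-dimethyl-8-oxoocta-2,6-dienoate
Conditions: MnO2 (activated, excess), CH2Cl2, rt
Reagents that add atoms: none
Why: MnO2 oxidises only the allylic alcohol (allylic alcohol oxidation) and leaves the E geometry intact.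

Step 14
Reactants: 20 the enal above
Product: 21 (2E,6E)-8-(2-{trans-4-[(tert-butyldimethylsilyl)oxy]-1-hydroxycyclohexyl}ethoxy)-3,7-dimethyl-8-oxoocta-2,6-dienoic acid
Conditions: NaClO2, NaH2PO4, 2-methylbut-2-ene, t-BuOH/H2O, 0 °C to rt
Reagents that add atoms: sodium chlorite, [Na+].[O-]Cl=O
Why: Pinnick oxidation gives the 3-methyl-2-enoic acid without E/Z isomerisation or deconjugation.

Step 15
Reactants: 22 N-(tert-butoxycarbonyl)-N-methylglycine; 23 (R)-4-[(tert-butyldimethylsilyl)oxy]cyclopent-2-en-1-one
Product: 24 tert-butyl ({(1S,2R)-2-[(tert-butyldimethylsilyl)oxy]-4-oxocyclopentyl}methyl)(methyl)carbamate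
Conditions: Ir[dF(CF3)ppy]2(dtbbpy)PF6 (1 mol %), K2HPO4, DMF, blue LEDs, rt
Reagents that add atoms: none
Why: Photoredox decarboxylative Giese addition: the carboxylate is oxidised by the excited photocatalyst, loses CO2, and the N-Boc-aminomethyl radical should add to the enone β-carbon anti to the silyloxy group, which sets the future C7a.

Step 16
Reactants: 24 the β-silyloxy ketone above
Product: 25 tert-butyl methyl{[(1R)-4-oxocyclopent-2-en-1-yl]methyl}carbamate
Conditions: DBU (1.1 equiv), CH2Cl2, −20 to 0 °C
Reagents that add atoms: none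
Why: E1cB β-elimination of silanolate moves the enone to the other side of the ring; the stereocentre from step 15 becomes the γ-carbon and should be kept if exposure to base is short.

Step 17
Reactants: 25 the enone above
Product: 27 tert-butyl methyl{[(1S,5R)-5-methyl-4-oxocyclopent-2-en-1-yl]methyl}carbamate, via lithium cross-conjugated dienolate 26 (not isolated)
Conditions: LiN(i-Pr)2 (1.05 equiv), THF, −78 °C; MeI, DMPU, −78 to −40 °C
Reagents that add atoms: iodomethane, CI
Why: Kinetic α′-deprotonation gives the cross-conjugated enolate, which should be methylated anti to the adjacent substituent (enolate alkylation), setting the trans C7 methyl group.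

Step 18
Reactants: 27 the methylated enone above; 28 2,3-dibromoprop-1-ene
Product: 30 (4S,5R)-4-{[(2-bromoprop-2-en-1-yl)(methyl)amino]methyl}-5-methylcyclopent-2-en-1-one, via secondary amine trifluoroacetate 29 (not isolated)
Conditions: CF3CO2H/CH2Cl2 1:4, 0 °C; evaporate; then 28 (1.1 equiv), K2CO3, MeCN, 0 °C to rt
Reagents that add atoms: none
Why: Acidolysis of the Boc group, then SN2 N-allylation of the freed secondary amine by the allylic bromide, which is irreversible whereas aza-Michael addition to the enone is reversible; stereocentres untouched.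

Step 19
Reactants: 30 the vinyl bromide above
Product: 31 (4aS,7R,7aS)-2,7-dimethyl-4-methylideneoctahydro-6H-cyclopenta[c]pyridin-6-one
Conditions: Pd(OAc)2 (10 mol %), PPh3 (20 mol %), HCO2Na (1.5 equiv), Et4NCl, DMF, 80 °C
Reagents that add atoms: none
Why: Reductive Mizoroki–Heck cyclisation: oxidative addition of zerovalent palladium to the vinyl bromide, 6-exo syn carbopalladation of the enone β-carbon from the face of the tether (cis ring fusion, sets C4a), and formate reduction of the palladium enolate, which has no syn β-hydrogen.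

Step 20
Reactants: 31 the exocyclic alkene above
Product: 32 (4S,4aR,7R,7aS)-2,4,7-trimethyloctahydro-6H-cyclopenta[c]pyridin-6-one
Conditions: H2 (1 atm), Pd/C, EtOAc, rt
Reagents that add atoms: none
Why: Heterogeneous hydrogenation of the exocyclic alkene from the convex face of the cis-fused bicycle should place H4 cis to H4a, giving the (4S) methyl group.

Step 21
Reactants: 32 the bicyclic ketone above
Product: 33 (4S,4aR,6R,7R,7aS)-2,4,7-trimethyloctahydro-1H-cyclopenta[c]pyridin-6-ol (6-epi-incarvilline)
Conditions: NaBH4, MeOH, −20 °C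
Reagents that add atoms: none
Why: Hydride attack from the convex face, anti to the piperidine ring, should give the 6R alcohol with OH trans to the C7 methyl group (diastereoselective ketone reduction), which is the epimer needed for inversion.

Step 22
Reactants: 21 the dienoic acid from step 14; 33 6-epi-incarvilline
Product: 35 1-(2-{trans-4-[(tert-butyldimethylsilyl)oxy]-1-hydroxycyclohexyl}ethyl) 8-[(4S,4aR,6S,7R,7aS)-2,4,7-trimethyloctahydro-1H-cyclopenta[c]pyridin-6-yl] (2E,6E)-2,6-dimethylocta-2,6-dienedioate, via alkoxytriphenylphosphonium carboxylate 34 (not isolated)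
Conditions: PPh3 (1.5 equiv), DIAD (1.5 equiv), THF, 0 °C to rt
Reagents that add atoms: none
Why: Mitsunobu esterification: the carboxylate displaces the alkoxyphosphonium group by SN2 from the convex face with inversion, setting the 6S ester; the acid carbonyl is never activated, so the 3-methyl-2-enoate cannot isomerise, and the tertiary alcohol and silyl ether are inert.

Step 23
Reactants: 35 the silyl ether above
Product: 36 CNP0298382.1, 1-[2-(trans-1,4-dihydroxycyclohexyl)ethyl] 8-[(4S,4aR,6S,7R,7aS)-2,4,7-trimethyloctahydro-1H-cyclopenta[c]pyridin-6-yl] (2E,6E)-2,6-dimethylocta-2,6-dienedioate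
Conditions: HF·pyridine, pyridine, THF, 0 °C to rt; aq NaHCO3
Reagents that add atoms: none
Why: Fluoride-mediated desilylation of the secondary silyl ether should leave both enoate esters, the tertiary alcohol and the amine (freed on bicarbonate work-up) intact.

**Compound list**

1 | 3-methylbut-3-en-1-ol (isoprenol) | CC(=C)CCO | starting material
2 | allyl bromide | C=CCBr | starting material
3 | isoprenol C,O-dilithio dianion | [Li]CC(=C)CCO[Li] | intermediate
4 | 3-methylidenehept-6-en-1-ol | C=CCCC(=C)CCO | intermediate
5 | tert-butyl (3-methylidenehept-6-en-1-yl) carbonate | C=CCCC(=C)CCOC(=O)OC(C)(C)C | intermediate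
6 | tert-butyl (3-methylidene-6-oxoheptyl) carbonate | CC(=O)CCC(=C)CCOC(=O)OC(C)(C)C | intermediate
7 | lithium 7-[(tert-butoxycarbonyl)oxy]-5-methylidenehept-1-en-2-olate | [Li]OC(=C)CCC(=C)CCOC(=O)OC(C)(C)C | intermediate
8 | tert-butyl {6-[(tert-butyldimethylsilyl)oxy]-3-methylidenehept-6-en-1-yl} carbonate | C=C(O[Si](C)(C)C(C)(C)C)CCC(=C)CCOC(=O)OC(C)(C)C | intermediate
9 | 1-{2-[(tert-butoxycarbonyl)oxy]ethyl}-4-oxocyclohexan-1-ylium | O=C1CC[C+](CCOC(=O)OC(C)(C)C)CC1 | intermediate
10 | 2-tert-butoxy-9-oxo-1,3-dioxaspiro[5.5]undecan-2-ylium | O=C1CCC2(CC1)CCO[C+](OC(C)(C)C)O2 | intermediate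
11 | 1,3-dioxaspiro[5.5]undecane-2,9-dione | O=C1CCC2(CC1)CCOC(=O)O2 | intermediate
12 | trans-9-hydroxy-1,3-dioxaspiro[5.5]undecan-2-one | O=C1OCC[C@]2(O1)CC[C@H](O)CC2 | intermediate
13 | trans-9-[(tert-butyldimethylsilyl)oxy]-1,3-dioxaspiro[5.5]undecan-2-one | O=C1OCC[C@]2(O1)CC[C@H](O[Si](C)(C)C(C)(C)C)CC2 | intermediate
14 | trans-4-[(tert-butyldimethylsilyl)oxy]-1-(2-hydroxyethyl)cyclohexan-1-ol | OCC[C@]1(O)CC[C@H](O[Si](C)(C)C(C)(C)C)CC1 | intermediate
15 | geranyl acetate | CC(=O)OC/C=C(\C)CCC=C(C)C | starting material
16 | (2E,6E)-3,7-dimethyl-8-oxoocta-2,6-dien-1-yl acetate | CC(=O)OC/C=C(\C)CC/C=C(\C)C=O | intermediate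
17 | (2E,6E)-8-acetoxy-2,6-dimethylocta-2,6-dienoic acid | CC(=O)OC/C=C(\C)CC/C=C(\C)C(=O)O | intermediate
18 | 2-{trans-4-[(tert-butyldimethylsilyl)oxy]-1-hydroxycyclohexyl}ethyl (2E,6E)-8-acetoxy-2,6-dimethylocta-2,6-dienoate | CC(=O)OC/C=C(\C)CC/C=C(\C)C(=O)OCC[C@]1(O)CC[C@H](O[Si](C)(C)C(C)(C)C)CC1 | intermediate
19 | 2-{trans-4-[(tert-butyldimethylsilyl)oxy]-1-hydroxycyclohexyl}ethyl (2E,6E)-8-hydroxy-2,6-dimethylocta-2,6-dienoate | OC/C=C(\C)CC/C=C(\C)C(=O)OCC[C@]1(O)CC[C@H](O[Si](C)(C)C(C)(C)C)CC1 | intermediate
20 | 2-{trans-4-[(tert-butyldimethylsilyl)oxy]-1-hydroxycyclohexyl}ethyl (2E,6E)-2,6-dimethyl-8-oxoocta-2,6-dienoate | O=C/C=C(\C)CC/C=C(\C)C(=O)OCC[C@]1(O)CC[C@H](O[Si](C)(C)C(C)(C)C)CC1 | intermediate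
21 | (2E,6E)-8-(2-{trans-4-[(tert-butyldimethylsilyl)oxy]-1-hydroxycyclohexyl}ethoxy)-3,7-dimethyl-8-oxoocta-2,6-dienoic acid | OC(=O)/C=C(\C)CC/C=C(\C)C(=O)OCC[C@]1(O)CC[C@H](O[Si](C)(C)C(C)(C)C)CC1 | intermediate
22 | N-(tert-butoxycarbonyl)-N-methylglycine | CN(CC(=O)O)C(=O)OC(C)(C)C | starting material
23 | (R)-4-[(tert-butyldimethylsilyl)oxy]cyclopent-2-en-1-one | O=C1C=C[C@H](O[Si](C)(C)C(C)(C)C)C1 | starting material
24 | tert-butyl ({(1S,2R)-2-[(tert-butyldimethylsilyl)oxy]-4-oxocyclopentyl}methyl)(methyl)carbamate | O=C1C[C@@H](CN(C)C(=O)OC(C)(C)C)[C@H](O[Si](C)(C)C(C)(C)C)C1 | intermediate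
25 | tert-butyl methyl{[(1R)-4-oxocyclopent-2-en-1-yl]methyl}carbamate | O=C1C=C[C@H](CN(C)C(=O)OC(C)(C)C)C1 | intermediate
26 | lithium cross-conjugated dienolate of 25 | [Li]OC1=C[C@@H](CN(C)C(=O)OC(C)(C)C)C=C1 | intermediate
27 | tert-butyl methyl{[(1S,5R)-5-methyl-4-oxocyclopent-2-en-1-yl]methyl}carbamate | O=C1C=C[C@H](CN(C)C(=O)OC(C)(C)C)[C@H]1C | intermediate
28 | 2,3-dibromoprop-1-ene | C=C(Br)CBr | starting material
29 | (4S,5R)-5-methyl-4-[(methylamino)methyl]cyclopent-2-en-1-one trifluoroacetate | O=C1C=C[C@H](CNC)[C@H]1C.OC(=O)C(F)(F)F | intermediate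
30 | (4S,5R)-4-{[(2-bromoprop-2-en-1-yl)(methyl)amino]methyl}-5-methylcyclopent-2-en-1-one | O=C1C=C[C@H](CN(C)CC(Br)=C)[C@H]1C | intermediate
31 | (4aS,7R,7aS)-2,7-dimethyl-4-methylideneoctahydro-6H-cyclopenta[c]pyridin-6-one | O=C1C[C@H]2[C@H](CN(C)CC2=C)[C@H]1C | intermediate
32 | (4S,4aR,7R,7aS)-2,4,7-trimethyloctahydro-6H-cyclopenta[c]pyridin-6-one | O=C1C[C@H]2[C@H](CN(C)C[C@H]2C)[C@H]1C | intermediate
33 | (4S,4aR,6R,7R,7aS)-2,4,7-trimethyloctahydro-1H-cyclopenta[c]pyridin-6-ol (6-epi-incarvilline) | O[C@@H]1C[C@H]2[C@H](CN(C)C[C@H]2C)[C@H]1C | intermediate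
34 | alkoxytriphenylphosphonium salt of 33 with the carboxylate of 21 | c1ccccc1[P+](c1ccccc1)(c1ccccc1)O[C@@H]1C[C@H]2[C@H](CN(C)C[C@H]2C)[C@H]1C.[O-]C(=O)/C=C(\C)CC/C=C(\C)C(=O)OCC[C@]1(O)CC[C@H](O[Si](C)(C)C(C)(C)C)CC1 | intermediate
35 | 1-(2-{trans-4-[(tert-butyldimethylsilyl)oxy]-1-hydroxycyclohexyl}ethyl) 8-[(4S,4aR,6S,7R,7aS)-2,4,7-trimethyloctahydro-1H-cyclopenta[c]pyridin-6-yl] (2E,6E)-2,6-dimethylocta-2,6-dienedioate | C/C(=C\C(=O)O[C@H]1C[C@H]2[C@H](CN(C)C[C@H]2C)[C@H]1C)CC/C=C(\C)C(=O)OCC[C@]1(O)CC[C@H](O[Si](C)(C)C(C)(C)C)CC1 | intermediate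
36 | CNP0298382.1 | C/C(=C\C(=O)O[C@H]1C[C@H]2[C@H](CN(C)C[C@H]2C)[C@H]1C)CC/C=C(\C)C(=O)OCC[C@]1(O)CC[C@H](O)CC1 | target

**Step count and risks**

Total step count: 23. Longest linear sequence: 14 steps (steps 1–8, 11–14, 22, 23).

Steps most likely to fail:

Step 5. The tertiary cation may lose a proton instead of being captured, or the radical cation may be desilylated back to the ketone before the C–C bond forms. The fallback sets out from compound 8 and comes back at compound 11. N-Iodosuccinimide (THF, −78 °C) converts 8 into the α-iodo ketone tert-butyl (7-iodo-3-methylidene-6-oxoheptyl) carbonate F1. A Kharasch-type iodine atom-transfer radical cyclisation ((Bu3Sn)2 10 mol %, visible light, benzene, 80 °C) then closes the same bond in the 6-endo mode to the tertiary iodide tert-butyl [2-(1-iodo-4-oxocyclohexyl)ethyl] carbonate F2. AgOTf with 2,6-di-tert-butylpyridine in CH2Cl2 ionises the iodide, and the Boc carbonyl closes the cyclic carbonate 11 with loss of isobutene.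

Step 19. Formate may reduce the vinylpalladium species before ring closure (hydrodebromination), or the palladium enolate may lose a β-hydrogen after isomerisation. The fallback sets out from compound 30 and comes back at compound 31: a radical-chain 6-exo cyclisation of the vinyl radical onto the enone ((Me3Si)3SiH, AIBN, toluene, 80 °C, slow addition). This replaces the organopalladium pathway and gives the same cis-fused ketone, so no new compound is made (F0).

Step 6. Facial selectivity may be poor if the ring reacts through the chair with the CH2 group axial. The fallback sets out from compound 11 and comes back at compound 12. NaBH4 (MeOH, −20 °C) attacks axially and should give the equatorial alcohol cis-9-hydroxy-1,3-dioxaspiro[5.5]undecan-2-one F3. Mitsunobu inversion with chloroacetic acid (PPh3, DIAD, THF) gives trans-2-oxo-1,3-dioxaspiro[5.5]undecan-9-yl chloroacetate F4. Thiourea with NaHCO3 in ethanol removes the chloroacetate without opening the carbonate and delivers 12.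

Further compounds

F1 | step 5 | tert-butyl (7-iodo-3-methylidene-6-oxoheptyl) carbonate | ICC(=O)CCC(=C)CCOC(=O)OC(C)(C)C
F2 | step 5 | tert-butyl [2-(1-iodo-4-oxocyclohexyl)ethyl] carbonate | O=C1CCC(I)(CCOC(=O)OC(C)(C)C)CC1
F0 | step 19 | none | none
F3 | step 6 | cis-9-hydroxy-1,3-dioxaspiro[5.5]undecan-2-one | O=C1OCC[C@]2(O1)CC[C@@H](O)CC2
F4 | step 6 | trans-2-oxo-1,3-dioxaspiro[5.5]undecan-9-yl chloroacetate | O=C1OCC[C@]2(O1)CC[C@H](OC(=O)CCl)CC2
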